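**Plan**

The target is the (1S,2R,3R) isomer of lyoniresinol. Tetralin numbering is used: C1 carries pendant ring C, C2 and C3 carry the CH2OH carbons C9 and C10, C4 is CH2, and ring A is C4a–C8a.
- Cuts, in retrosynthetic order: the three O-benzyl groups; the C9 alcohol back to a vinyl group; C1–C2 (ring B); then C4–C4a and C1–C8a on ring A; in the side-chain fragment, the alkene (metathesis) and the Cα–CH2OBn bond.
- Enabling feature: C4a and C8a are adjacent ring A carbons bearing C4 and C1, with the C8 methoxy group next to C8a. This is the pattern left when a carbon nucleophile and then a carbon electrophile add across a 3-methoxyaryne.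
- Forward order: three fragments are made; one flask joins the alkyl chain and the diarylmethanol carbon to ring A (no ring formed); ring B then closes by cation–allylsilane cyclisation; the vinyl group becomes CH2OH; hydrogenolysis ends the route.
- Stereochemistry: C3 comes from an oxazolidinone-controlled alkylation; C2 and C1 are relayed from C3 in the chair-like ring closure.

Key step: step 8

Remark on the chemistry: the C1 carbon is brought in as an aldehyde so that the coupling gives the ionisable diarylmethanol directly (both carbinol epimers, which converge on ionisation), and any Z allylsilane from the metathesis is carried along because the silicon-bearing carbon ends as the terminal vinyl carbon.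

**Route**

Step 1
Reactants: 1 4-bromo-2,6-dimethoxyphenol
Product: 2 2-(benzyloxy)-5-bromo-1,3-dimethoxybenzene
Conditions: BnBr, K2CO3, DMF, 60 °C
Reagents that add atoms: benzyl bromide, BrCc1ccccc1
Why: Williamson ether synthesis; the phenoxide displaces bromide from benzyl bromide and the aryl bromide is inert to carbonate.

Step 2
Reactants: 3 syringaldehyde (4-hydroxy-3,5-dimethoxybenzaldehyde)
Product: 4 4-(benzyloxy)-3,5-dimethoxybenzaldehyde
Conditions: BnBr, K2CO3, DMF, 60 °C
Reagents that add atoms: benzyl bromide, BrCc1ccccc1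
Why: Williamson benzylation of the acidic phenol; the aldehyde has no α-hydrogen and is untouched.

Step 3
Reactants: 5 but-3-enoic acid; 6 (4S)-4-benzyl-1,3-oxazolidin-2-one
Product: 8 (4S)-4-benzyl-3-(but-3-enoyl)-1,3-oxazolidin-2-one, via mixed anhydride 7 (not isolated)
Conditions: PivCl, Et3N, THF, −20 °C; then 6, LiCl, −20 °C → rt
Reagents that add atoms: none
Why: N-acylation of the oxazolidinone through the pivalic mixed anhydride (LiCl/Et3N protocol), which transfers the less hindered acyl group and is mild enough to keep the double bond out of conjugation.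

Step 4
Reactants: 8 (4S)-4-benzyl-3-(but-3-enoyl)-1,3-oxazolidin-2-one
Product: 10 (4S)-4-benzyl-3-[(2R)-2-[(benzyloxy)methyl]but-3-enoyl]-1,3-oxazolidin-2-one, via titanium enolate 9 (not isolated)
Conditions: TiCl4, iPr2NEt, CH2Cl2, 0 °C; then BnOCH2Cl, 0 °C
Reagents that add atoms: benzyl chloromethyl ether, ClCOCc1ccccc1
Why: Evans asymmetric alkylation through the chelated titanium (Z)-enolate; the dienolate should react at its α-carbon on the face away from the C4 benzyl group, setting the (R) centre that becomes C3.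

Step 5
Reactants: 10 (4S)-4-benzyl-3-[(2R)-2-[(benzyloxy)methyl]but-3-enoyl]-1,3-oxazolidin-2-one
Product: 11 (2S)-2-[(benzyloxy)methyl]but-3-en-1-ol
Conditions: LiBH4, MeOH (1 equiv), THF, 0 °C
Reagents that add atoms: none
Why: Reductive cleavage of the N-acyl oxazolidinone at the exocyclic carbonyl releases the auxiliary without enolising the stereocentre (the descriptor changes only because the priorities change).

Step 6
Reactants: 11 (2S)-2-[(benzyloxy)methyl]but-3-en-1-ol
Product: 12 ({[(2R)-2-(bromomethyl)but-3-en-1-yl]oxy}methyl)benzene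
Conditions: CBr4, PPh3, CH2Cl2, 0 °C
Reagents that add atoms: carbon tetrabromide, BrC(Br)(Br)Br
Why: Appel bromination; substitution takes place at the primary carbon only, so the neighbouring stereocentre is untouched.

Step 7
Reactants: 12 ({[(2R)-2-(bromomethyl)but-3-en-1-yl]oxy}methyl)benzene; 13 allyltrimethylsilane
Product: 14 [(2E,4R)-4-[(benzyloxy)methyl]-5-bromopent-2-en-1-yl]trimethylsilane
Conditions: 13 (4 equiv), second-generation Grubbs catalyst (H2IMes)(PCy3)Cl2Ru=CHPh (5 mol %), CH2Cl2, 40 °C
Reagents that add atoms: none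
Why: Olefin cross-metathesis of the terminal alkene with excess allylsilane, driven by loss of ethene and favouring the E alkene; the alkyl bromide and benzyl ether are tolerated by the ruthenium carbene.

Step 8
Reactants: 14 [(2E,4R)-4-[(benzyloxy)methyl]-5-bromopent-2-en-1-yl]trimethylsilane; 2 2-(benzyloxy)-5-bromo-1,3-dimethoxybenzene; 4 4-(benzyloxy)-3,5-dimethoxybenzaldehyde
Product: 19 [4-(benzyloxy)-3,5-dimethoxyphenyl]{3-(benzyloxy)-6-[(2R,3E)-2-[(benzyloxy)methyl]-5-(trimethylsilyl)pent-3-en-1-yl]-2,4-dimethoxyphenyl}methanol (both carbinol epimers), via Grignard reagent 15 (not isolated), via aryllithium 16 (not isolated), via aryne 17 (not isolated), via arylmagnesium bromide 18 (not isolated)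
Conditions: 14, Mg turnings, THF, rt (gives 15, 1.5 equiv); 2, LiTMP (lithium 2,2,6,6-tetramethylpiperidide, 1.1 equiv), THF, −78 °C; 15 added, −78 °C → rt; then 4 (2.5 equiv), −78 °C → rt; aq. NH4Cl
Reagents that add atoms: none
Why: LiTMP removes the proton flanked by bromine and methoxy in 2 (the two ortho hydrogens of the symmetric bromide are equivalent) to give aryllithium 16, which loses LiBr on warming to give the 3-methoxy-type aryne 17. Grignard reagent 15 adds to the aryne carbon remote from the methoxy group (future C4a), because the inductively withdrawing, magnesium-coordinating methoxy group stabilises the carbanion developing at the adjacent carbon (future C8a); this is the known carbomagnesiation of 3-alkoxyarynes followed by trapping of the ortho-alkoxy arylmagnesium with a carbonyl electrophile. Arylmagnesium 18 then undergoes 1,2-addition to aldehyde 4, so ring A receives C4 and C1 on neighbouring carbons in one flask and no ring closes. The only new stereocentre, the carbinol carbon, forms without control and is erased by ionisation in step 9, while the (R) centre and the allylsilane of 15 ride through as spectators. The selectivity needed is regiochemical (alkyl at C4a, carbinol carbon at C8a beside the C8 methoxy group) and is secured by the single methoxy group flanking the aryne; the excess of 15 keeps the aryne from being taken by the amide base or by 18.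

Step 9
Reactants: 19 [4-(benzyloxy)-3,5-dimethoxyphenyl]{3-(benzyloxy)-6-[(2R,3E)-2-[(benzyloxy)methyl]-5-(trimethylsilyl)pent-3-en-1-yl]-2,4-dimethoxyphenyl}methanol
Product: 21 (1S,2R,3R)-7-(benzyloxy)-3-[(benzyloxy)methyl]-1-[4-(benzyloxy)-3,5-dimethoxyphenyl]-2-ethenyl-6,8-dimethoxy-1,2,3,4-tetrahydronaphthalene, via diarylmethyl cation 20 (not isolated)
Conditions: BF3·OEt2 (0.2 equiv), CH2Cl2, −78 → −20 °C; aq. NaHCO3
Reagents that add atoms: none
Why: Intramolecular Hosomi–Sakurai-type cation–olefin cyclisation: the Lewis acid ionises the doubly benzylic alcohol, the allylsilane carbon next to C3 attacks the cation to close the six-membered ring B (the other alkene carbon stays outside the ring and becomes the vinyl group as silicon leaves), and a chair-like transition state with CH2OBn at C3, the alkene residue at C2 and the pendant aryl at C1 all pseudo-equatorial should set C2 trans to C3 and C1 trans to C2.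

Step 10
Reactants: 21 (1S,2R,3R)-7-(benzyloxy)-3-[(benzyloxy)methyl]-1-[4-(benzyloxy)-3,5-dimethoxyphenyl]-2-ethenyl-6,8-dimethoxy-1,2,3,4-tetrahydronaphthalene
Product: 23 (1S,2R,3R)-7-(benzyloxy)-3-[(benzyloxy)methyl]-1-[4-(benzyloxy)-3,5-dimethoxyphenyl]-6,8-dimethoxy-1,2,3,4-tetrahydronaphthalene-2-carbaldehyde, via diol 22 (not isolated)
Conditions: OsO4 (2 mol %), NaIO4 (4 equiv), 2,6-lutidine, dioxane/H2O (3:1), rt
Reagents that add atoms: sodium periodate, [Na+].[O-]I(=O)(=O)=O; osmium tetroxide (oxygen carrier), O=[Os](=O)(=O)=O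
Why: Lemieux–Johnson oxidation (catalytic dihydroxylation, then periodate cleavage in the same flask) of the monosubstituted alkene, buffered by 2,6-lutidine so that the electron-rich arenes and benzyl ethers are left alone; C2 already sits in the favoured all-trans arrangement.

Step 11
Reactants: 23 (1S,2R,3R)-7-(benzyloxy)-3-[(benzyloxy)methyl]-1-[4-(benzyloxy)-3,5-dimethoxyphenyl]-6,8-dimethoxy-1,2,3,4-tetrahydronaphthalene-2-carbaldehyde
Product: 24 {(1S,2R,3R)-7-(benzyloxy)-3-[(benzyloxy)methyl]-1-[4-(benzyloxy)-3,5-dimethoxyphenyl]-6,8-dimethoxy-1,2,3,4-tetrahydronaphthalen-2-yl}methanol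
Conditions: NaBH4, MeOH/THF, 0 °C
Reagents that add atoms: none
Why: Borohydride reduction of the aldehyde to the primary alcohol, carried out promptly so that C2 has no chance to epimerise.

Step 12
Reactants: 24 {(1S,2R,3R)-7-(benzyloxy)-3-[(benzyloxy)methyl]-1-[4-(benzyloxy)-3,5-dimethoxyphenyl]-6,8-dimethoxy-1,2,3,4-tetrahydronaphthalen-2-yl}methanol
Product: 25 [(1S,2R,3R)-7-hydroxy-1-(4-hydroxy-3,5-dimethoxyphenyl)-3-(hydroxymethyl)-6,8-dimethoxy-1,2,3,4-tetrahydronaphthalen-2-yl]methanol
Conditions: H2 (1 atm), Pd/C (10 wt %), MeOH/EtOAc, rt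
Reagents that add atoms: none
Why: Hydrogenolysis of the two aryl benzyl ethers and the alkyl benzyl ether over palladium on carbon; no alkene remains and the C1–aryl bonds are not cleaved under these conditions.

**Compound list**

1 | 4-bromo-2,6-dimethoxyphenol | COc1cc(Br)cc(OC)c1O | starting material
2 | 2-(benzyloxy)-5-bromo-1,3-dimethoxybenzene | COc1cc(Br)cc(OC)c1OCc1ccccc1 | intermediate
3 | syringaldehyde (4-hydroxy-3,5-dimethoxybenzaldehyde) | COc1cc(C=O)cc(OC)c1O | starting material
4 | 4-(benzyloxy)-3,5-dimethoxybenzaldehyde | COc1cc(C=O)cc(OC)c1OCc1ccccc1 | intermediate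
5 | but-3-enoic acid | C=CCC(=O)O | starting material
6 | (4S)-4-benzyl-1,3-oxazolidin-2-one | O=C1N[C@@H](Cc2ccccc2)CO1 | starting material
7 | but-3-enoic pivalic anhydride | C=CCC(=O)OC(=O)C(C)(C)C | intermediate (not isolated)
8 | (4S)-4-benzyl-3-(but-3-enoyl)-1,3-oxazolidin-2-one | C=CCC(=O)N1[C@@H](Cc2ccccc2)COC1=O | intermediate
9 | trichlorotitanium (Z)-dienolate of 8 | C=C/C=C(\O[Ti](Cl)(Cl)Cl)N1[C@@H](Cc2ccccc2)COC1=O | intermediate (not isolated)
10 | (4S)-4-benzyl-3-[(2R)-2-[(benzyloxy)methyl]but-3-enoyl]-1,3-oxazolidin-2-one | C=C[C@H](COCc1ccccc1)C(=O)N1[C@@H](Cc2ccccc2)COC1=O | intermediate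
11 | (2S)-2-[(benzyloxy)methyl]but-3-en-1-ol | OC[C@@H](COCc1ccccc1)C=C | intermediate
12 | ({[(2R)-2-(bromomethyl)but-3-en-1-yl]oxy}methyl)benzene | BrC[C@@H](COCc1ccccc1)C=C | intermediate
13 | allyltrimethylsilane | C=CC[Si](C)(C)C | starting material
14 | [(2E,4R)-4-[(benzyloxy)methyl]-5-bromopent-2-en-1-yl]trimethylsilane | BrC[C@@H](COCc1ccccc1)/C=C/C[Si](C)(C)C | intermediate
15 | {(2R,3E)-2-[(benzyloxy)methyl]-5-(trimethylsilyl)pent-3-en-1-yl}magnesium bromide | Br[Mg]C[C@@H](COCc1ccccc1)/C=C/C[Si](C)(C)C | intermediate (not isolated)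
16 | [3-(benzyloxy)-6-bromo-2,4-dimethoxyphenyl]lithium | [Li]c1c(Br)cc(OC)c(OCc2ccccc2)c1OC | intermediate (not isolated)
17 | 4-(benzyloxy)-3,5-dimethoxybenzyne | COC1=CC#CC(OC)=C1OCc1ccccc1 | intermediate (not isolated)
18 | {3-(benzyloxy)-6-[(2R,3E)-2-[(benzyloxy)methyl]-5-(trimethylsilyl)pent-3-en-1-yl]-2,4-dimethoxyphenyl}magnesium bromide | COc1cc(C[C@@H](COCc2ccccc2)/C=C/C[Si](C)(C)C)c([Mg]Br)c(OC)c1OCc1ccccc1 | intermediate (not isolated)
19 | [4-(benzyloxy)-3,5-dimethoxyphenyl]{3-(benzyloxy)-6-[(2R,3E)-2-[(benzyloxy)methyl]-5-(trimethylsilyl)pent-3-en-1-yl]-2,4-dimethoxyphenyl}methanol, both carbinol epimers | COc1cc(C(O)c2c(C[C@@H](COCc3ccccc3)/C=C/C[Si](C)(C)C)cc(OC)c(OCc3ccccc3)c2OC)cc(OC)c1OCc1ccccc1 | intermediate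
20 | diarylmethyl cation derived from 19 | COc1cc([CH+]c2c(C[C@@H](COCc3ccccc3)/C=C/C[Si](C)(C)C)cc(OC)c(OCc3ccccc3)c2OC)cc(OC)c1OCc1ccccc1 | intermediate (not isolated)
21 | (1S,2R,3R)-7-(benzyloxy)-3-[(benzyloxy)methyl]-1-[4-(benzyloxy)-3,5-dimethoxyphenyl]-2-ethenyl-6,8-dimethoxy-1,2,3,4-tetrahydronaphthalene | COc1cc([C@H]2c3c(cc(OC)c(OCc4ccccc4)c3OC)C[C@@H](COCc3ccccc3)[C@@H]2C=C)cc(OC)c1OCc1ccccc1 | intermediate
22 | 1-{(1S,2R,3R)-7-(benzyloxy)-3-[(benzyloxy)methyl]-1-[4-(benzyloxy)-3,5-dimethoxyphenyl]-6,8-dimethoxy-1,2,3,4-tetrahydronaphthalen-2-yl}ethane-1,2-diol, both carbinol epimers | COc1cc([C@H]2c3c(cc(OC)c(OCc4ccccc4)c3OC)C[C@@H](COCc3ccccc3)[C@@H]2C(O)CO)cc(OC)c1OCc1ccccc1 | intermediate (not isolated)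
23 | (1S,2R,3R)-7-(benzyloxy)-3-[(benzyloxy)methyl]-1-[4-(benzyloxy)-3,5-dimethoxyphenyl]-6,8-dimethoxy-1,2,3,4-tetrahydronaphthalene-2-carbaldehyde | COc1cc([C@H]2c3c(cc(OC)c(OCc4ccccc4)c3OC)C[C@@H](COCc3ccccc3)[C@@H]2C=O)cc(OC)c1OCc1ccccc1 | intermediate
24 | {(1S,2R,3R)-7-(benzyloxy)-3-[(benzyloxy)methyl]-1-[4-(benzyloxy)-3,5-dimethoxyphenyl]-6,8-dimethoxy-1,2,3,4-tetrahydronaphthalen-2-yl}methanol | COc1cc([C@H]2c3c(cc(OC)c(OCc4ccccc4)c3OC)C[C@@H](COCc3ccccc3)[C@@H]2CO)cc(OC)c1OCc1ccccc1 | intermediate
25 | [(1S,2R,3R)-7-hydroxy-1-(4-hydroxy-3,5-dimethoxyphenyl)-3-(hydroxymethyl)-6,8-dimethoxy-1,2,3,4-tetrahydronaphthalen-2-yl]methanol | COc1cc([C@H]2c3c(cc(OC)c(O)c3OC)C[C@@H](CO)[C@@H]2CO)cc(OC)c1O | target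

**Summary**

Total step count: 12. Longest linear sequence: 10 steps (steps 3 to 12, from but-3-enoic acid).

**Steps most likely to fail**

1. Step 8. The aryne may be consumed by the amide base, by arylmagnesium 18 or by aryllithium 16 faster than by the β-branched Grignard reagent. The Grignard reagent may also erode through homoallyl–cyclopropylcarbinyl shuffling or Wurtz coupling before it is used. The fallback forms the two ring A bonds in separate, known operations and sets out from 2, 4 and 14. Aryllithium 16 is generated as in step 8, held at −78 °C and quenched directly with aldehyde 4 (directed ortho-metalation with carbonyl capture) to give [4-(benzyloxy)-3,5-dimethoxyphenyl][3-(benzyloxy)-6-bromo-2,4-dimethoxyphenyl]methanol F1. Bromide 14 is converted with zinc dust and LiCl in THF into {(2R,3E)-2-[(benzyloxy)methyl]-5-(trimethylsilyl)pent-3-en-1-yl}zinc bromide F2. Negishi coupling of F1 with F2 (Pd(OAc)2, SPhos, THF, hydroxyl group left free) should then put the alkyl chain on the former bromide carbon and return to the route at 19.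

2. Step 9. The planar cation 20 may be captured on both faces (poor control at C1), or the allylsilane may be lost by protonation before the ring closes. The fallback closes the ring on a carbonyl group and sets C1 in a separate hydride delivery; it sets out from 19. Oxidation with Dess–Martin periodinane should give [4-(benzyloxy)-3,5-dimethoxyphenyl]{3-(benzyloxy)-6-[(2R,3E)-2-[(benzyloxy)methyl]-5-(trimethylsilyl)pent-3-en-1-yl]-2,4-dimethoxyphenyl}methanone F3. TiCl4-promoted intramolecular Hosomi–Sakurai addition to the ketone (CH2Cl2, −78 °C) should give (2S,3R)-7-(benzyloxy)-3-[(benzyloxy)methyl]-1-[4-(benzyloxy)-3,5-dimethoxyphenyl]-2-ethenyl-6,8-dimethoxy-1,2,3,4-tetrahydronaphthalen-1-ol F4, with vinyl and CH2OBn trans (the descriptor at C2 differs only through the priorities). Ionic hydrogenation (Et3SiH, BF3·OEt2, CH2Cl2, −78 °C) is expected to deliver hydride pseudo-axially, anti to the axial C2–H, leaving aryl and vinyl trans and returning to the route at 21. This stereochemical outcome is a prediction from the half-chair model and is the weak point of this fallback.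

3. Step 4. The β,γ-double bond may move into conjugation with the imide carbonyl during enolisation, or the dienolate may be alkylated at its γ-carbon. The fallback enters the same dienolate from the conjugated isomer and sets out from 6. Acylation with (E)-but-2-enoyl chloride (n-BuLi, THF, −78 °C) gives (4S)-4-benzyl-3-[(2E)-but-2-enoyl]-1,3-oxazolidin-2-one F5. γ-Deprotonation with NaHMDS (NaN(SiMe3)2, THF, −78 °C) gives the sodium (Z)-dienolate of the butenoyl imide F6. α-Alkylation with benzyl chloromethyl ether (deconjugative Evans alkylation, same facial control by the C4 benzyl group) should return to the route at 10.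

**Further compounds**

F1 | step 8 | [4-(benzyloxy)-3,5-dimethoxyphenyl][3-(benzyloxy)-6-bromo-2,4-dimethoxyphenyl]methanol | COc1cc(C(O)c2c(Br)cc(OC)c(OCc3ccccc3)c2OC)cc(OC)c1OCc1ccccc1
F2 | step 8 | {(2R,3E)-2-[(benzyloxy)methyl]-5-(trimethylsilyl)pent-3-en-1-yl}zinc bromide | Br[Zn]C[C@@H](COCc1ccccc1)/C=C/C[Si](C)(C)C
F3 | step 9 | [4-(benzyloxy)-3,5-dimethoxyphenyl]{3-(benzyloxy)-6-[(2R,3E)-2-[(benzyloxy)methyl]-5-(trimethylsilyl)pent-3-en-1-yl]-2,4-dimethoxyphenyl}methanone | COc1cc(C(=O)c2c(C[C@@H](COCc3ccccc3)/C=C/C[Si](C)(C)C)cc(OC)c(OCc3ccccc3)c2OC)cc(OC)c1OCc1ccccc1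
F4 | step 9 | (2S,3R)-7-(benzyloxy)-3-[(benzyloxy)methyl]-1-[4-(benzyloxy)-3,5-dimethoxyphenyl]-2-ethenyl-6,8-dimethoxy-1,2,3,4-tetrahydronaphthalen-1-ol | COc1cc(C2(O)c3c(cc(OC)c(OCc4ccccc4)c3OC)C[C@@H](COCc3ccccc3)[C@@H]2C=C)cc(OC)c1OCc1ccccc1
F5 | step 4 | (4S)-4-benzyl-3-[(2E)-but-2-enoyl]-1,3-oxazolidin-2-one | C/C=C/C(=O)N1[C@@H](Cc2ccccc2)COC1=O
F6 | step 4 | sodium (Z)-dienolate of the butenoyl imide | [Na+].C=C/C=C(\[O-])N1[C@@H](Cc2ccccc2)COC1=O
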